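A small charge of capture agent goes into the flask, 0.0249 M against 0.083 M of substrate, so the examination starts there.

the same everywhere: substrate 0.083 M
- summer: first nucleophile 0.80 equiv; second nucleophile 1.05 equiv; capture agent 0.012 M; run made earlier
- winter: first nucleophile 0.80 equiv; second nucleophile 1.05 equiv; capture agent 0.050 M; run made earlier
- spring: first nucleophile 0.80 equiv; second nucleophile 2.1 equiv; capture agent 0.0249 M; run made earlier
- flask: first nucleophile 0.800 equiv; second nucleophile 1.05 equiv; capture agent 0.0249 M; time 15 h

| run | time / h | target / % | other capture product / % | substrate / % |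
|---|---|---|---|---|
| summer | 2.50 | 2.3 | 36.4 | 0.1 |
| summer | 5.00 | 3.1 | 36.2 | 0.1 |
| summer | 8.00 | 1.7 | 36.3 | 0 |
| summer | 10.0 | 2.1 | 36.0 | 0 |
| summer | 12.0 | 1.4 | 35.9 | 0.3 |
| summer | 15.0 | 3.3 | 36.4 | 0.9 |
| summer | 20.0 | 2.8 | 36.5 | 0 |
| winter | 2.50 | 1.4 | 35.3 | 0.2 |
| winter | 5.00 | 1.8 | 36.5 | 0.3 |
| winter | 8.00 | 2.3 | 35.3 | 0 |
| winter | 10.0 | 2.2 | 35.4 | 0 |
| winter | 12.0 | 3.4 | 35.1 | 0 |
| winter | 15.0 | 3.1 | 35.3 | 0 |
| winter | 20.0 | 1.7 | 36.8 | 0 |
| spring | 4.00 | 0.8 | 49.6 | 0.8 |
| spring | 8.00 | 1.6 | 49.5 | 0.3 |
| spring | 10.0 | 1.8 | 50.7 | 0.1 |
| spring | 15.0 | 0.6 | 49.1 | 0 |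
| spring | 20.0 | 1.5 | 48.8 | 0 |

(standard deviation of a reading: 0.5 percentage points)



- share of target in target plus other capture product at 12 s
- share of target in target plus other capture product at 12 min
- share of target in target plus other capture product at 15 h
- which of target and other capture product there is more of at 15 h

Does the capture agent matter? Going from 0.012 M in the summer run to 0.050 M in the winter run, target over other capture product reads 0.0658 and then 0.0637, a change of no weight, so I give it zeroth order in this ratio.

What does move the ratio? The spring run, with 2.1 equiv of second nucleophile for 1.05 equiv, reads 0.0254 against a pooled 0.0648. Spring target averages 1.26% with a scatter of 0.5 percentage points per reading, so I read this loosely as inverse first order in second nucleophile.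

What do you carry? A selectivity factor S, target over other capture product multiplied by c(second nucleophile)/c(first nucleophile), which as a reading, from the pooled ratio and the charges, is 0.0850. Both nucleophiles then compete for one species, which is my assumption, because first nucleophile was held at 0.80 equiv in each run.

And the flask? S gives a ratio of 0.0648, so a share of 6.08% at 15 h, with other capture product ahead.

But is that share valid early? The readings begin at 2.50 h, and summer target reads 2.8% at 20.0 h although 0.80 equiv of first nucleophile was charged. If first nucleophile leaves by another route, the early ratio stands above the end ratio, so I expect early shares not below 6.08%, and I name no number.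

The forecast gives 5% at 12 s, 5.2% at 12 min, 6% at 15 h and other capture product ahead, remarking “The early values are extrapolated”; my reckoning agrees at 15 h and differs on the earliest share, which I expect not below 6.08%.

The flask gives 14.4% at 12 s, 6.02% at 12 min and 5.98% at 15 h, with 2.28% of target and 35.8% of other capture product.

    2 substrate → homo dimer (k = 0.0270 /M/s)
    first nucleophile → decomposed reagent (k = 0.0170 /s)
    open intermediate → solvolysis product (k = 8.90 /s)
    open intermediate + capture agent → trapped intermediate (k = 1.40 /M/s)
    second nucleophile + open intermediate → other capture product (k = 120 /M/s)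
    substrate → open intermediate (k = 0.00630 /s)
    first nucleophile + open intermediate → target (k = 29.0 /M/s)

By 1.50 h the flask holds 0% of its first nucleophile and 65.9% of its second, and S, read from end amounts, speaks of the finished run, not of the share at 12 s. Take the neighbouring flask with 0.480 equiv of first nucleophile, its other charges as in the recipe. S gives it a ratio of 0.0389, a share of 3.74% at 15 h. That neighbouring flask stores a share of 3.72%, with 1.40% of target.

All runs stem from a simulated flask with constants of no real substance; the scatter is artificial.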